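**Remarks on the chemistry.** Atoms carry the briarane numbers of the target (C1–C20) in every intermediate. α is the face of ring A that holds H10 and the C1–C2 bond; β is the face that holds the C1 methyl group (C15). Compound 28 is a mixture at C17 and compounds 38–40 are mixtures at C17 (that centre is left open in their SMILES); steps 18 and 26 settle it.

## Analysis of the target

The target (44) is a briarane. A cyclohexene (ring A: C1, C10–C14, C11=C12 with methyl C20) is fused through C1–C10 to a ten-membered carbocycle (C1–C10). That ring holds a (Z)-trisubstituted C5=C6 alkene and a γ-lactone (C7–O–C19(=O)–C17–C8) fused trans across C7–C8.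

There are eight stereocentres: quaternary C1 (methyl C15), C2 and C14 (acetoxy), C10, C9 (hydroxyl), C8 (tertiary hydroxyl), C7 and C17. In an extended drawing of C14–C1–C2 the two acyloxy groups and C10 lie on one side and the C1 methyl on the other. C9 leaves C10 cis to that methyl, so the two carbocycles are trans-fused. H7 and the C8 hydroxyl are trans, and the C17 methyl is cis to the C8 hydroxyl.

Sensitive groups are the two acetates, the β-hydroxy lactone (C17 can epimerise and the C8 oxygen can be lost through the lactone enolate), the free 8,9-diol and the (Z)-alkene.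

The hard part is a medium ring whose closure must also deliver a fully substituted carbinol (C8) flanked by two further carbinols (C7, C9), next to the crowded C14/C1/C2/C10 array around a quaternary carbon.

The strategy rests on one feature. The lactone oxygen joins C7 to C19, and C19 is tied through C17 to C8. With C19 at the alcohol level and a C17=C8 double bond, C7–O–C19–C17=C8 is an allyl ether whose [2,3]-shift makes exactly the C7–C8 bond.

## Retrosynthetic reasoning

**44 back to 41.** Only protecting groups change. Silyl ethers at C2/C14 and MOM ethers at C8/C9 are chosen so that the silyl groups leave first (42), the acetates go onto the only free hydroxyls (43) and the MOM groups leave last. A selective acetylation of a tetraol is thus avoided.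

**41 back to 36.** The lactone C19–O7 bond is cut and C19 is reduced to an alkene terminus, which gives the isopropenyl carbinol 36. Forward, anti-Markovnikov hydration (38) and oxidative lactonisation (40) re-form the C–O bond. C17, now α to the carbonyl, is set by equilibration (41) because no kinetic control is expected in the hydration.

**36 back to 34 (key disconnection).** The C7–C8 bond is cut and O7 is reconnected to C19, which turns the ten-membered carbocycle into the thirteen-membered ether 34. This removes the medium-ring closure and both carbinol centres C7 and C8 in one operation. Forward, the [2,3]-Wittig shift must occur from a C7 carbanion onto a fully substituted enol-ether carbon.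

**34 back to 33.** The C7–O bond is cut. A neryl-type allylic bromide at C7 and an alkoxide at C19 are the stable polarity; a halide at C19 next to the enol ether would not survive.

**33 back to 26 and 27.** The enol-ether allylic alcohol comes from ester 29, and 29 from β-keto ester 28 by O-alkylation of its chelated enolate. Cutting C8–C17 of 28 leaves α-alkoxy ester 26 and ethyl propanoate (27), joined by a Claisen condensation.

**26 back to 21 and 22.** The C9–C10 bond is cut by a Johnson–Claisen rearrangement of the 12β-allylic alcohol 21 with orthoester 22, which transfers chirality from C12 to C10 and places the alkene at C11=C12. The C9 oxygen is added afterwards by enolate hydroxylation of 24, because the acyclic enolate has a clearer facial bias than a glycolate Claisen transition state on this ring.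

**21 back to 19.** The C12 hydroxyl comes from allylic oxidation of 20. Ring A of 20 is opened at C10=C11 to the acyclic diene 19 (ring-closing metathesis forward).

**19 back to 13 and 14.** The C14 carbinol is taken back to ketone 16 (1,3-syn reduction directed by the C2 hydroxyl). The C13–C14 bond is cut to Weinreb amide 13 and the Grignard reagent 15 made from bromide 14.

**13 back to 7 and 4.** The C1 methyl is removed (Fráter–Seebach alkylation forward, 10 to 12). The C1–C2 bond is cut by an Evans aldol between crotonyl imide 7 and aldehyde 4. These two reactions set C2 and C1 with known sense, and the vinyl group supplies C10.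

**4 back to 1; 7 back to 5 and 6.** Aldehyde 4 is nerol (1) after protection and excision of its isopropylidene end, so the (Z)-C5=C6 alkene is bought. Imide 7 is the acylation product of oxazolidinone 5 and acyl chloride 6.

## Alternatives that were turned down

**Alternative 1:** The bonds C4–C5 and C6–C7 on either side of the trisubstituted alkene are cut. Forward, an alkylcopper reagent carrying ring A and C2–C4 would add syn across an alkyne, and the alkenylcopper would be acylated by an acyl chloride holding C7–C9, giving enone A1.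
- For it: the alkene geometry follows from the syn addition, two fragments of similar size meet in one pot, and the route is more convergent than the chosen one, which is long and linear.
- Against it: the alkene is the one element the chosen route obtains for nothing from nerol (1). A1 still lacks the ten-membered ring, the lactone and the centres C7, C8, C9 and C17. The C7 ketone of A1 must be reduced with control, C8 must be built by addition to a hindered ketone, and a medium-ring closure without built-in stereocontrol remains. The (Z)-enone can also isomerise.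
- Comparison: the chosen strategy is weaker on convergence, but its key step closes the ring and sets C7 and C8 together.

**Alternative 2:** The lactone is cut at C17–C19 and C19–O7. Forward, a cobalt carbonyl catalyst would open a C8–C17 spiro-epoxide at C17 under carbonylation and the C7 hydroxyl would capture the acyl group, giving A2.
- For it: the lactone, the free C8 hydroxyl and C17 (by invertive opening) arrive in one late step. That is shorter and better controlled at C17 than the hydroboration, oxidation and equilibration used here, and it needs no protecting group on O8.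
- Against it: the step presupposes the finished ten-membered carbocycle with an exocyclic C8=C17 alkene of defined geometry, epoxidised on one face, so it does not address the ring. Epoxide carbonylation normally ends with the epoxide oxygen capturing the acyl group (a β-lactone), so capture by the C7 hydroxyl is not the default course. A spiro-epoxide next to a fully substituted centre can also rearrange to a carbonyl compound under the Lewis-acidic catalyst.
- Comparison: this is an endgame, not a ring strategy. The chosen route uses the same lactone atoms as the tether that closes the ring.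

**Alternative 3:** The C1–C10 bond is cut. Forward, a Lewis acid would open a C1–C2 epoxide in a fourteen-membered cembranoid-type ring, the C10=C11 alkene would attack C1, and loss of H12 would give A3.
- For it: ring A, the ten-membered ring, the quaternary C1, C10 and the C2 hydroxyl form in one biomimetic step. On step economy for ring A this is clearly stronger than the chosen route, which spends about a dozen steps there.
- Against it: the outcome depends on the conformation of a flexible macrocycle that already carries the lactone. Proton loss can go to C20, the C5=C6 alkene can take part, and the epoxide can rearrange. The macrocyclic precursor needs its own long synthesis and macrocyclisation, and nothing in the substrate can be tuned if the cyclisation goes the wrong way.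
- Comparison: the chosen route gives up this economy for predictable models at every ring A centre and one late, well-defined risky step.

Key step: step 23

## Route

Step 1
Reactants: 1 nerol
Product: 2 neryl 4-methoxybenzyl ether
Conditions: NaH, 4-methoxybenzyl chloride, Bu4NI (cat.), THF/DMF, 0 °C to rt
Reagents that add atoms: 4-methoxybenzyl chloride, COc1ccc(CCl)cc1
Why: Williamson etherification of a primary allylic alcohol; the (Z)-alkene that becomes C5=C6 is taken from nerol unchanged, and the PMB group is the only one in the route that DDQ removes.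

Step 2
Reactants: 2 neryl 4-methoxybenzyl ether
Product: 3 6,7-epoxyneryl 4-methoxybenzyl ether
Conditions: mCPBA (1 equiv), NaHCO3, CH2Cl2, −20 to 0 °C
Reagents that add atoms: 3-chloroperbenzoic acid, OOC(=O)c1cccc(Cl)c1
Why: Prilezhaev epoxidation; the allylic ether oxygen lowers the nucleophilicity of the 2,3-alkene, so one equivalent of peracid should take the remote trisubstituted alkene, as with neryl and geranyl esters and ethers.

Step 3
Reactants: 3 6,7-epoxyneryl 4-methoxybenzyl ether
Product: 4 (4Z)-6-[(4-methoxybenzyl)oxy]-4-methylhex-4-enal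
Conditions: H5IO6, THF/H2O, 0 °C to rt
Reagents that add atoms: none
Why: Epoxide opening and periodate glycol cleavage in one operation remove the isopropylidene carbons as acetone and leave the C2 aldehyde; the (Z)-alkene and the PMB ether are inert.

Step 4
Reactants: 5 (4S)-4-benzyl-1,3-oxazolidin-2-one; 6 (2E)-but-2-enoyl chloride
Product: 7 (4S)-4-benzyl-3-[(2E)-but-2-enoyl]-1,3-oxazolidin-2-one
Conditions: n-BuLi, THF, −78 °C; then 6, −78 to 0 °C
Reagents that add atoms: none
Why: N-acylation of the lithiated oxazolidinone, the standard entry to Evans imides.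

Step 5
Reactants: 7 (4S)-4-benzyl-3-[(2E)-but-2-enoyl]-1,3-oxazolidin-2-one; 4 (4Z)-6-[(4-methoxybenzyl)oxy]-4-methylhex-4-enal
Product: 9 (4S)-4-benzyl-3-[(2S,3R,6Z)-2-ethenyl-3-hydroxy-8-[(4-methoxybenzyl)oxy]-6-methyloct-6-enoyl]-1,3-oxazolidin-2-one, via boron dienolate 8 (not isolated)
Conditions: n-Bu2BOTf, Et3N, CH2Cl2, −78 to 0 °C; 4, −78 to 0 °C; H2O2, pH 7 buffer, MeOH
Reagents that add atoms: none
Why: Evans syn-aldol reaction of the (Z)-boron dienolate formed by γ-deprotonation of the crotonyl imide; bond formation at the α-carbon through the chair transition state on the enolate face away from the benzyl group sets C2 and gives the 2,3-syn α-vinyl adduct. The vinyl group later supplies C10.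

Step 6
Reactants: 9 Evans aldol adduct
Product: 10 methyl (2S,3R,6Z)-2-ethenyl-3-hydroxy-8-[(4-methoxybenzyl)oxy]-6-methyloct-6-enoate
Conditions: MeMgBr, MeOH, CH2Cl2, 0 °C
Reagents that add atoms: methanol, CO
Why: Transesterification of the N-acyl oxazolidinone by magnesium methoxide releases the auxiliary under conditions mild enough to avoid retro-aldol cleavage and conjugation of the β,γ-unsaturated ester.

Step 7
Reactants: 10 methyl (2S,3R,6Z)-2-ethenyl-3-hydroxy-8-[(4-methoxybenzyl)oxy]-6-methyloct-6-enoate
Product: 12 methyl (2S,3R,6Z)-2-ethenyl-3-hydroxy-8-[(4-methoxybenzyl)oxy]-2,6-dimethyloct-6-enoate, via dilithium dianion 11 (not isolated)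
Conditions: LiN(i-Pr)2 (2.3 equiv), THF, −78 to −20 °C; MeI, DMPU, −78 to 0 °C; NH4Cl (aq)
Reagents that add atoms: iodomethane, CI
Why: Fráter–Seebach alkylation; the lithium alkoxide chelates the ester dienolate and iodomethane adds at the α-carbon (the normal site for lithium ester dienolates) on the chelate face away from the C3 chain, i.e. anti to the C2 oxygen. C1 thus becomes quaternary with methyl anti and vinyl syn to the C2 hydroxyl.

Step 8
Reactants: 12 methyl ester with quaternary C1
Product: 13 (2S,3R,6Z)-2-ethenyl-3-hydroxy-N-methoxy-8-[(4-methoxybenzyl)oxy]-N,2,6-trimethyloct-6-enamide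
Conditions: MeNH(OMe)·HCl, i-PrMgCl, THF, −20 to 0 °C
Reagents that add atoms: N,O-dimethylhydroxylamine hydrochloride, CNOC.Cl
Why: Weinreb amide formation by aminolysis of the ester with the chloromagnesium amide; the quaternary α-carbon cannot epimerise and the free hydroxyl is carried as its magnesium alkoxide.

Step 9
Reactants: 13 Weinreb amide; 14 4-bromo-2-methylbut-1-ene
Product: 16 (6S,7R,10Z)-6-ethenyl-7-hydroxy-12-[(4-methoxybenzyl)oxy]-2,6,10-trimethyldodeca-1,10-dien-5-one, via (3-methylbut-3-enyl)magnesium bromide 15 (not isolated)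
Conditions: 14, Mg, THF; then 13, THF, −20 to 0 °C; NH4Cl (aq)
Reagents that add atoms: none
Why: Grignard addition to a Weinreb amide stops at the ketone because the chelated tetrahedral intermediate survives until work-up; one equivalent of 15 is consumed by the hydroxyl, and the low temperature guards against retro-aldol cleavage.

Step 10
Reactants: 16 β-hydroxy ketone
Product: 18 (5S,6R,7R,10Z)-6-ethenyl-12-[(4-methoxybenzyl)oxy]-2,6,10-trimethyldodeca-1,10-diene-5,7-diol, via diethylboron chelate 17 (not isolated)
Conditions: Et2BOMe, THF/MeOH (4:1), −78 °C; NaBH4; then H2O2, NaOH (aq)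
Reagents that add atoms: none
Why: Narasaka–Prasad reduction; the boron chelate between the C2 oxygen and the C14 ketone is attacked axially by borohydride, anti to the axial substituent of the quaternary C1, which gives the 1,3-syn diol and sets C14.

Step 11
Reactants: 18 syn-diol
Product: 19 bis-TBS ether of 18
Conditions: TBSOTf, 2,6-lutidine, CH2Cl2, 0 °C to rt
Reagents that add atoms: tert-butyldimethylsilyl triflate, CC(C)(C)[Si](C)(C)OS(=O)(=O)C(F)(F)F
Why: Silylation with the silyl triflate is needed for the two hindered secondary hydroxyls next to the quaternary carbon; the silyl ethers survive every step up to step 27.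

Step 12
Reactants: 19 bis-TBS ether
Product: 20 ring A cyclohexene (C10=C11 alkene with C20 methyl, 1β-methyl, 14α-OTBS, C1 side chain C2(OTBS)–C7(OPMB) with the (5Z)-alkene)
Conditions: (H2IMes)(PCy3)Cl2Ru=CHPh (second-generation Grubbs catalyst, 5 mol%), CH2Cl2, 40 °C
Reagents that add atoms: none
Why: Ring-closing metathesis of the vinyl group on C1 with the 1,1-disubstituted alkene closes six-membered ring A and forms the trisubstituted C10=C11 alkene; the trisubstituted C5=C6 alkene does not engage the ruthenium carbene under these conditions.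

Step 13
Reactants: 20 ring A cyclohexene
Product: 21 12β-hydroxy derivative of 20
Conditions: SeO2 (cat.), t-BuOOH, CH2Cl2, 0 °C to rt
Reagents that add atoms: tert-butyl hydroperoxide, CC(C)(C)OO; selenium dioxide (oxygen relay), O=[Se]=O
Why: Riley allylic hydroxylation (ene reaction, then [2,3]-shift of the allylseleninic acid) oxidises the ring CH2 next to the methyl-bearing alkene carbon, the usual site in 1-methylcyclohexenes; the C5=C6 alkene is deactivated by its allylic ether oxygen. Both pericyclic steps are suprafacial, so the hydroxyl appears on the face that selenium attacks at C10, the β face that carries only the C1 methyl group.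

Step 14
Reactants: 21 12β-allylic alcohol; 22 triethyl orthoacetate
Product: 24 ethyl 2-(ring A-10β-yl)acetate (C11=C12 alkene, 1β-methyl, 14α-OTBS, side chain as in 20), via ketene acetal 23 (not isolated)
Conditions: EtCO2H (cat.), xylene, 140 °C, removal of EtOH
Reagents that add atoms: none
Why: Johnson–Claisen rearrangement; the mixed ketene acetal rearranges suprafacially, moves the alkene to C11=C12 and forms the C9–C10 bond on the β face, cis to the C1 methyl group, so C10 is set by chirality transfer from C12.

Step 15
Reactants: 24 ethyl ester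
Product: 25 (9R)-9-hydroxy derivative of 24
Conditions: KN(SiMe3)2, THF, −78 °C; 2-(phenylsulfonyl)-3-phenyloxaziridine; NH4Cl (aq)
Reagents that add atoms: 2-(phenylsulfonyl)-3-phenyloxaziridine, O=S(=O)(N1OC1c1ccccc1)c1ccccc1
Why: Enolate hydroxylation with the Davis oxaziridine; 1,3-allylic strain holds H10 in the enolate plane, and the oxidant approaches the face flanked by the flat alkene carbon C11 and away from the quaternary C1, which should give the 9R alcohol of the target.

Step 16
Reactants: 25 α-hydroxy ester
Product: 26 9-O-MOM ether of 25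
Conditions: MOMCl, i-Pr2NEt, CH2Cl2, 0 °C to rt
Reagents that add atoms: chloromethyl methyl ether, COCCl
Why: Standard acetal protection of a secondary alcohol; this MOM group stays until the last step.

Step 17
Reactants: 26 α-alkoxy ester; 27 ethyl propanoate
Product: 28 β-keto ester (C8 ketone, C17 methyl, C19 ethyl ester; mixture at C17)
Conditions: LiN(i-Pr)2, 27 (3.5 equiv), THF, −78 °C; then 26, −78 to −30 °C; AcOH
Reagents that add atoms: none
Why: Crossed Claisen condensation; the excess lithium enolate of 27 acylates on the activated α-alkoxy ester and deprotonates the β-keto ester as it forms, which protects the product and the C9 centre. C17 is planarised in the next step.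

Step 18
Reactants: 28 β-keto ester
Product: 29 (Z)-MOM enol ether ester (C8 oxygen cis to C19)
Conditions: NaH, THF, 0 °C; MOMCl, 0 °C
Reagents that add atoms: chloromethyl methyl ether, COCCl
Why: O-alkylation of the internally chelated sodium enolate (sodium between the two carbonyl oxygens) by the hard electrophile MOMCl should fix the enol-ether geometry with the C8 oxygen cis to C19, as the key step requires.

Step 19
Reactants: 29 enol ether ester
Product: 30 C7 alcohol
Conditions: DDQ, CH2Cl2/pH 7 buffer, 0 °C
Reagents that add atoms: none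
Why: Oxidative PMB cleavage; the enol ether is conjugated to the ester and therefore too electron-poor to react, and silyl and MOM ethers are untouched.

Step 20
Reactants: 30 C7 alcohol
Product: 32 C7 allylic bromide, via allylic mesylate 31 (not isolated)
Conditions: MsCl, Et3N, THF, −40 °C; LiBr, −40 to 0 °C
Reagents that add atoms: lithium bromide, [Li+].[Br-]
Why: Mesylation and bromide displacement at a primary allylic carbon proceed without allylic transposition or loss of the (Z)-geometry, as in the preparation of neryl bromide.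

Step 21
Reactants: 32 bromo ester
Product: 33 bromo allylic alcohol (C19 hydroxyl)
Conditions: i-Bu2AlH, CH2Cl2, −78 °C; aqueous sodium potassium tartrate
Reagents that add atoms: none
Why: Hydride reduction of the β-alkoxy acrylate to the allylic alcohol; alkyl bromides are inert to this hydride at −78 °C, and the neutral work-up spares the acid-sensitive enol ether.

Step 22
Reactants: 33 bromo allylic alcohol
Product: 34 thirteen-membered C7–O–C19 ether (C8 MOM enol ether, C9 MOM ether, C2 and C14 TBS ethers)
Conditions: NaH, THF, high dilution (slow addition of 33), rt to 45 °C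
Reagents that add atoms: none
Why: Intramolecular Williamson etherification under high dilution; the C19 alkoxide displaces the primary allylic bromide at C7 (SN2, not SN2' at the hindered C5), a closure that is established for rings of this size with allylic halides.

Step 23
Reactants: 34 thirteen-membered ether
Product: 36 ten-membered C7 alcohol with C8 MOM ether and C8 isopropenyl group, via 7-lithio ether 35 (not isolated)
Conditions: n-BuLi, THF, −78 to −20 °C; NH4Cl (aq)
Reagents that add atoms: none
Why: Proposed new method: n-BuLi removes a C7 proton (allylic to C5=C6 and α to the ether oxygen); the carbanion bonds through C7 to the enol-ether carbon C8 while the O–C19 bond breaks suprafacially across C19–C17=C8 in a five-membered envelope transition state, so the alkoxide ends on C7, C8 becomes the MOM-protected tertiary carbinol and C17–C19 become the isopropenyl group. The closest known reaction type is the [2,3]-Wittig ring contraction of thirteen-membered bis-allylic and allylic propargylic ethers to ten-membered carbocycles; a fully substituted, oxygen-bearing migration terminus has not been used in it. The ten-membered ring is closed by sigmatropic ring contraction (thirteen to ten atoms): the new C7–C8 bond is transannular and forms inside the cyclic array C7–O–C19–C17–C8, not by an end-to-end cyclisation. C8 is controlled by the (Z)-enol-ether geometry together with the face of attack: 1,3-allylic strain with the C17 methyl group holds H9 in the enol-ether plane, the ring tether through C10 brings C7 to the face on which C10 lies, and the C9 OMOM group stays on the other face. C7 is controlled by the envelope: the C6 vinyl substituent takes the exo position away from the C17 methyl group, which places C6 syn to the C8 oxygen and gives the trans relation of H7 and the C8 oxygen. The step needs lithiation at C7 and not at C19, and a [2,3]- and not a [1,2]-shift; a C19 anion would be destabilised by the electron-rich, fully substituted enol ether while the C7 anion is an ordinary alkoxyallyl anion, and low temperature together with the electrophilic character of the oxygen-bearing C8 favours the concerted shift.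

Step 24
Reactants: 36 isopropenyl carbinol
Product: 38 C7,C19-diol (primary alcohol at C19; mixture at C17), via bis-borane adduct 37 (not isolated)
Conditions: 9-BBN (excess), THF, 0 °C to rt; NaOH, H2O2, 0 °C
Reagents that add atoms: hydrogen peroxide, OO
Why: Hydroboration–oxidation; 9-BBN adds to 1,1-disubstituted alkenes far faster than to trisubstituted ones, so only the isopropenyl group reacts (boron on C19) after the C7 hydroxyl has consumed one equivalent. No useful control at C17 is expected, and both epimers are carried on.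

Step 25
Reactants: 38 diol
Product: 40 γ-lactone (C8, C9 MOM ethers, C2, C14 TBS ethers; mixture at C17), via lactol 39 (not isolated)
Conditions: PhI(OAc)2, TEMPO (cat.), CH2Cl2, rt
Reagents that add atoms: none
Why: Oxidative lactonisation of a 1,4-diol; the nitroxyl catalyst oxidises the primary alcohol selectively, the aldehyde is trapped by the C7 hydroxyl as the lactol, and this is oxidised to the lactone, which re-forms the C19–O7 bond that the key step broke.

Step 26
Reactants: 40 lactone (C17 mixture)
Product: 41 lactone with the C17 configuration of the target (17R; methyl cis to the C8 oxygen)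
Conditions: DBU, toluene, rt to 40 °C
Reagents that add atoms: none
Why: Base-mediated epimerisation α to the lactone carbonyl should converge on the epimer with the methyl group trans to the ring carbon C9 and cis to the smaller C8 oxygen. The amidine is a weak enough base that reprotonation of the enolate should outrun β-elimination of the C8 alkoxy group.

Step 27
Reactants: 41 lactone
Product: 42 C2,C14-diol
Conditions: HF·pyridine, pyridine, THF, 0 °C to rt
Reagents that add atoms: none
Why: Fluoride cleavage of both silyl ethers under mildly acidic conditions that leave the MOM ethers, the lactone and C17 untouched.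

Step 28
Reactants: 42 diol
Product: 43 C2,C14-diacetate with C8, C9 MOM ethers
Conditions: Ac2O, pyridine, DMAP (cat.), CH2Cl2, rt
Reagents that add atoms: acetic anhydride, CC(=O)OC(C)=O
Why: Acylation of the only two free hydroxyls; DMAP catalysis is needed for secondary alcohols next to the quaternary carbon.

Step 29
Reactants: 43 diacetate bis-MOM ether
Product: 44 target
Conditions: Me2BBr, CH2Cl2, −78 °C; then NaHCO3 (aq), THF
Reagents that add atoms: none
Why: The bromoborane cleaves MOM ethers, including tertiary ones, at the acetal carbon at low temperature and leaves acetates, the lactone and alkenes alone, so the 8,9-diol is freed without acyl loss or migration.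

## Compound list

1 | nerol, (2Z)-3,7-dimethylocta-2,6-dien-1-ol | CC(C)=CCC/C(C)=C\CO | starting material
2 | neryl 4-methoxybenzyl ether | COc1ccc(COC/C=C(C)\CCC=C(C)C)cc1 | intermediate
3 | 6,7-epoxyneryl 4-methoxybenzyl ether (racemic at the epoxide) | COc1ccc(COC/C=C(C)\CCC2OC2(C)C)cc1 | intermediate
4 | (4Z)-6-[(4-methoxybenzyl)oxy]-4-methylhex-4-enal (C2–C7, C16) | COc1ccc(COC/C=C(C)\CCC=O)cc1 | intermediate
5 | (4S)-4-benzyl-1,3-oxazolidin-2-one | O=C1N[C@@H](Cc2ccccc2)CO1 | starting material
6 | (2E)-but-2-enoyl chloride | C/C=C/C(Cl)=O | starting material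
7 | (4S)-4-benzyl-3-[(2E)-but-2-enoyl]-1,3-oxazolidin-2-one | C/C=C/C(=O)N1[C@@H](Cc2ccccc2)COC1=O | intermediate
8 | (Z)-dibutylboron dienolate of 7 | C=C/C=C(\OB(CCCC)CCCC)N1[C@@H](Cc2ccccc2)COC1=O | intermediate
9 | (4S)-4-benzyl-3-[(2S,3R,6Z)-2-ethenyl-3-hydroxy-8-[(4-methoxybenzyl)oxy]-6-methyloct-6-enoyl]-1,3-oxazolidin-2-one | O=C([C@@H](C=C)[C@H](O)CC/C(C)=C\COCc3ccc(OC)cc3)N1[C@@H](Cc2ccccc2)COC1=O | intermediate
10 | methyl (2S,3R,6Z)-2-ethenyl-3-hydroxy-8-[(4-methoxybenzyl)oxy]-6-methyloct-6-enoate | COC(=O)[C@@H](C=C)[C@H](O)CC/C(C)=C\COCc1ccc(OC)cc1 | intermediate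
11 | dilithium alkoxide dienolate of 10 | COC(O[Li])=C(C=C)[C@H](O[Li])CC/C(C)=C\COCc1ccc(OC)cc1 | intermediate
12 | methyl (2S,3R,6Z)-2-ethenyl-3-hydroxy-8-[(4-methoxybenzyl)oxy]-2,6-dimethyloct-6-enoate | COC(=O)[C@@](C)(C=C)[C@H](O)CC/C(C)=C\COCc1ccc(OC)cc1 | intermediate
13 | (2S,3R,6Z)-2-ethenyl-3-hydroxy-N-methoxy-8-[(4-methoxybenzyl)oxy]-N,2,6-trimethyloct-6-enamide | CON(C)C(=O)[C@@](C)(C=C)[C@H](O)CC/C(C)=C\COCc1ccc(OC)cc1 | intermediate
14 | 4-bromo-2-methylbut-1-ene | C=C(C)CCBr | starting material
15 | (3-methylbut-3-enyl)magnesium bromide | C=C(C)CC[Mg]Br | intermediate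
16 | (6S,7R,10Z)-6-ethenyl-7-hydroxy-12-[(4-methoxybenzyl)oxy]-2,6,10-trimethyldodeca-1,10-dien-5-one | C=C(C)CCC(=O)[C@@](C)(C=C)[C@H](O)CC/C(C)=C\COCc1ccc(OC)cc1 | intermediate
17 | diethylboron chelate (C2–O–BEt2 borinate) of 16 | CCB(CC)O[C@H](CC/C(C)=C\COCc1ccc(OC)cc1)[C@](C)(C=C)C(=O)CCC(C)=C | intermediate
18 | (5S,6R,7R,10Z)-6-ethenyl-12-[(4-methoxybenzyl)oxy]-2,6,10-trimethyldodeca-1,10-diene-5,7-diol | C=C(C)CC[C@H](O)[C@@](C)(C=C)[C@H](O)CC/C(C)=C\COCc1ccc(OC)cc1 | intermediate
19 | 5,7-bis-O-TBS ether of 18 | C=C(C)CC[C@H](O[Si](C)(C)C(C)(C)C)[C@@](C)(C=C)[C@H](O[Si](C)(C)C(C)(C)C)CC/C(C)=C\COCc1ccc(OC)cc1 | intermediate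
20 | ring A cyclohexene: C10=C11 alkene (C20 methyl), 1β-methyl, 14α-OTBS, C1 side chain C2(OTBS)–C3–C4–C5(Me)=C6–C7(OPMB), (5Z) | CC1=C[C@@](C)([C@H](O[Si](C)(C)C(C)(C)C)CC/C(C)=C\COCc2ccc(OC)cc2)[C@@H](O[Si](C)(C)C(C)(C)C)CC1 | intermediate
21 | 12β-hydroxy derivative of 20 | CC1=C[C@@](C)([C@H](O[Si](C)(C)C(C)(C)C)CC/C(C)=C\COCc2ccc(OC)cc2)[C@@H](O[Si](C)(C)C(C)(C)C)C[C@@H]1O | intermediate
22 | triethyl orthoacetate, 1,1,1-triethoxyethane | CCOC(C)(OCC)OCC | starting material
23 | mixed ketene acetal of 21 (12β-O–C(OEt)=CH2) | CC1=C[C@@](C)([C@H](O[Si](C)(C)C(C)(C)C)CC/C(C)=C\COCc2ccc(OC)cc2)[C@@H](O[Si](C)(C)C(C)(C)C)C[C@@H]1OC(=C)OCC | intermediate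
24 | ethyl 2-(ring A-10β-yl)acetate: C9H2–C8 ester on C10, C11=C12 alkene, 1β-methyl, 14α-OTBS, side chain as in 20 | CCOC(=O)C[C@H]1C(C)=CC[C@H](O[Si](C)(C)C(C)(C)C)[C@]1(C)[C@H](O[Si](C)(C)C(C)(C)C)CC/C(C)=C\COCc2ccc(OC)cc2 | intermediate
25 | (9R)-9-hydroxy derivative of 24 | CCOC(=O)[C@H](O)[C@H]1C(C)=CC[C@H](O[Si](C)(C)C(C)(C)C)[C@]1(C)[C@H](O[Si](C)(C)C(C)(C)C)CC/C(C)=C\COCc2ccc(OC)cc2 | intermediate
26 | 9-O-MOM ether of 25 | CCOC(=O)[C@H](OCOC)[C@H]1C(C)=CC[C@H](O[Si](C)(C)C(C)(C)C)[C@]1(C)[C@H](O[Si](C)(C)C(C)(C)C)CC/C(C)=C\COCc2ccc(OC)cc2 | intermediate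
27 | ethyl propanoate | CCC(=O)OCC | starting material
28 | β-keto ester: C8 ketone, C17 methyl, C19 ethyl ester, 9-OMOM (mixture at C17) | CCOC(=O)C(C)C(=O)[C@H](OCOC)[C@H]1C(C)=CC[C@H](O[Si](C)(C)C(C)(C)C)[C@]1(C)[C@H](O[Si](C)(C)C(C)(C)C)CC/C(C)=C\COCc2ccc(OC)cc2 | intermediate
29 | (Z)-MOM enol ether ester: C8(OMOM)=C17(Me)–C19 ethyl ester, C8 oxygen cis to C19, C7 OPMB | CCOC(=O)/C(C)=C(OCOC)/[C@H](OCOC)[C@H]1C(C)=CC[C@H](O[Si](C)(C)C(C)(C)C)[C@]1(C)[C@H](O[Si](C)(C)C(C)(C)C)CC/C(C)=C\COCc2ccc(OC)cc2 | intermediate
30 | C7 alcohol from 29 | CCOC(=O)/C(C)=C(OCOC)/[C@H](OCOC)[C@H]1C(C)=CC[C@H](O[Si](C)(C)C(C)(C)C)[C@]1(C)[C@H](O[Si](C)(C)C(C)(C)C)CC/C(C)=C\CO | intermediate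
31 | C7 mesylate of 30 | CCOC(=O)/C(C)=C(OCOC)/[C@H](OCOC)[C@H]1C(C)=CC[C@H](O[Si](C)(C)C(C)(C)C)[C@]1(C)[C@H](O[Si](C)(C)C(C)(C)C)CC/C(C)=C\COS(C)(=O)=O | intermediate
32 | C7 allylic bromide ester | CCOC(=O)/C(C)=C(OCOC)/[C@H](OCOC)[C@H]1C(C)=CC[C@H](O[Si](C)(C)C(C)(C)C)[C@]1(C)[C@H](O[Si](C)(C)C(C)(C)C)CC/C(C)=C\CBr | intermediate
33 | bromo allylic alcohol: C19 hydroxyl, C7 bromide | OC/C(C)=C(OCOC)/[C@H](OCOC)[C@H]1C(C)=CC[C@H](O[Si](C)(C)C(C)(C)C)[C@]1(C)[C@H](O[Si](C)(C)C(C)(C)C)CC/C(C)=C\CBr | intermediate
34 | thirteen-membered C7–O–C19 ether with C8 MOM enol ether, C9 MOM ether, C2 and C14 TBS ethers | C[Si](C)(C(C)(C)C)O[C@H]1CC=C(C)[C@@H]2[C@@H](OCOC)/C(OCOC)=C(C)/COC/C=C(C)\CC[C@@H](O[Si](C)(C)C(C)(C)C)[C@@]12C | intermediate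
35 | 7-lithio derivative of 34 | C[Si](C)(C(C)(C)C)O[C@H]1CC=C(C)[C@@H]2[C@@H](OCOC)/C(OCOC)=C(C)/COC([Li])/C=C(C)\CC[C@@H](O[Si](C)(C)C(C)(C)C)[C@@]12C | intermediate
36 | ten-membered C7 alcohol with C8 MOM ether and C8 isopropenyl group | C[Si](C)(C(C)(C)C)O[C@H]1CC=C(C)[C@@H]2[C@@H](OCOC)[C@](OCOC)(C(C)=C)[C@H](/C=C(/C)CC[C@@H](O[Si](C)(C)C(C)(C)C)[C@@]12C)O | intermediate
37 | C19-(9-BBN) adduct of 36 with the C7 oxygen as 9-BBN borinate (mixture at C17) | C[Si](C)(C(C)(C)C)O[C@H]1CC=C(C)[C@@H]2[C@@H](OCOC)[C@](OCOC)(C(C)CB3C4CCCC3CCC4)[C@H](/C=C(/C)CC[C@@H](O[Si](C)(C)C(C)(C)C)[C@@]12C)OB5C6CCCC5CCC6 | intermediate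
38 | C7,C19-diol (mixture at C17) | C[Si](C)(C(C)(C)C)O[C@H]1CC=C(C)[C@@H]2[C@@H](OCOC)[C@](OCOC)(C(C)CO)[C@H](/C=C(/C)CC[C@@H](O[Si](C)(C)C(C)(C)C)[C@@]12C)O | intermediate
39 | lactol (C19 hemiacetal on O7; mixture at C17 and C19) | C[Si](C)(C(C)(C)C)O[C@H]1CC=C(C)[C@@H]2[C@@H](OCOC)[C@@]3(OCOC)[C@H](/C=C(/C)CC[C@@H](O[Si](C)(C)C(C)(C)C)[C@@]12C)OC(O)C3C | intermediate
40 | γ-lactone, 8,9-bis-MOM, 2,14-bis-TBS (mixture at C17) | C[Si](C)(C(C)(C)C)O[C@H]1CC=C(C)[C@@H]2[C@@H](OCOC)[C@@]3(OCOC)[C@H](/C=C(/C)CC[C@@H](O[Si](C)(C)C(C)(C)C)[C@@]12C)OC(=O)C3C | intermediate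
41 | (17R)-γ-lactone, 8,9-bis-MOM, 2,14-bis-TBS | C[Si](C)(C(C)(C)C)O[C@H]1CC=C(C)[C@@H]2[C@@H](OCOC)[C@@]3(OCOC)[C@H](/C=C(/C)CC[C@@H](O[Si](C)(C)C(C)(C)C)[C@@]12C)OC(=O)[C@@H]3C | intermediate
42 | 2,14-diol, 8,9-bis-MOM lactone | O[C@H]1CC=C(C)[C@@H]2[C@@H](OCOC)[C@@]3(OCOC)[C@H](/C=C(/C)CC[C@@H](O)[C@@]12C)OC(=O)[C@@H]3C | intermediate
43 | 2,14-diacetate, 8,9-bis-MOM lactone | CC(=O)O[C@H]1CC=C(C)[C@@H]2[C@@H](OCOC)[C@@]3(OCOC)[C@H](/C=C(/C)CC[C@@H](OC(C)=O)[C@@]12C)OC(=O)[C@@H]3C | intermediate
44 | target | CC(=O)O[C@H]1CC=C(C)[C@@H]2[C@@H](O)[C@@]3(O)[C@H](/C=C(/C)CC[C@@H](OC(C)=O)[C@@]12C)OC(=O)[C@@H]3C | target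

## Step count and uncertain steps

Total: 29 steps. Longest linear sequence: 28 steps from nerol (1), steps 1–3 and 5–29; step 4 prepares imide 7 on the side.

**Step 23 (key step).** The most likely failures are no rearrangement (the fully substituted enol-ether terminus is hindered, so a [1,2]-shift or decomposition of the carbanion can take over), lithiation at C19, or bond formation on the other enol-ether face, which would give the 7,8-bis-epimer. Fallback by known chemistry, setting out from β-keto ester 28 and returning at lactone 40: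
- DDQ removes the PMB group to give the C7 alcohol keto ester F1.
- MnO2 oxidises it to the (Z)-enal keto ester F2.
- An intramolecular pinacol coupling with low-valent titanium (TiCl3(DME)1.5, Zn–Cu couple, DME), or with SmI2, joins the C7 aldehyde to the C8 ketone; the C7 alkoxide closes onto the C19 ester and gives the 8-hydroxy lactone F3 (mixture at C17).
- MOMCl, i-Pr2NEt and NaI at 50 °C protect the tertiary hydroxyl and give 40.
The facial course of the pinacol coupling is not secured by a model and would have to be established.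

**Step 13.** The ene step may lose face or site selectivity (attack on the α face, on the C20 methyl or on the side-chain alkene), or over-oxidation to the enone may dominate. Fallback, setting out from 20 and returning at 21:
- The crude oxidation mixture is taken to enone F4 with Dess–Martin periodinane.
- Luche reduction (NaBH4, CeCl3·7H2O, MeOH) should give the 12α-alcohol F5, by hydride attack anti to the axial substituent on C14 as in 5-substituted cyclohexenones.
- Mitsunobu reaction with 4-nitrobenzoic acid (PPh3, DIAD) inverts C12 to the 12β-ester F6.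
- K2CO3 in MeOH gives 21.

**Step 15.** Facial selectivity of the enolate oxidation may be poor, because the two flanking ring carbons differ less than the model assumes. Fallback, setting out from 24 and returning at 25: the 9-epi alcohol F7 is separated and inverted by Mitsunobu reaction with 4-nitrobenzoic acid to the 9R 4-nitrobenzoate F8, and K2CO3 in EtOH gives 25.

**Step 17.** Acylation of the hindered ester may be slow, so that proton transfer at C9 (epimerisation) or self-condensation of the propanoate enolate competes. Fallback, setting out from 26 and returning at 28: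
- i-Bu2AlH at −78 °C gives the α-alkoxy aldehyde F9.
- The lithium enolate of 27 adds at −78 °C to give the β-hydroxy ester F10 (mixture at C8 and C17).
- Dess–Martin periodinane gives 28.

**Step 22.** Intermolecular etherification (oligomers) or loss of HBr from the allylic bromide may outrun ring closure. Fallback, setting out from 29 and returning at 34:
- i-Bu2AlH gives the C19 allylic alcohol F11, with the PMB group still on C7.
- Ethyl chloroformate and pyridine give the C19 ethyl carbonate F12.
- DDQ gives the C7 alcohol carbonate F13.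
- Pd(PPh3)4 (zerovalent palladium) in THF under high dilution ionises the carbonate, and the C7 alkoxide attacks the allyl complex at its unhindered C19 end to give 34. The fully substituted C8 end should keep the enol-ether geometry.

**Step 26.** β-Elimination of the C8 alkoxy group through the lactone enolate may compete, or the equilibrium may not favour the wanted epimer strongly enough. Fallback, setting out from 36 and returning at 41:
- ClSiHMe2 and Et3N give the C7 dimethylsilyl ether F14.
- Intramolecular hydrosilylation with Pt2[(CH2=CHSiMe2)2O]3 closes the six-membered oxasilacycle F15; in the chair transition state C6, C9 and the C17 methyl are all equatorial, which is the target configuration at C17.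
- Tamao–Fleming oxidation (KF, KHCO3, H2O2) gives the (17S)-diol F16.
- TEMPO and PhI(OAc)2 give 41.

## Further compounds

F1 | step 23 | C7 alcohol β-keto ester (28 without PMB) | CCOC(=O)C(C)C(=O)[C@H](OCOC)[C@H]1C(C)=CC[C@H](O[Si](C)(C)C(C)(C)C)[C@]1(C)[C@H](O[Si](C)(C)C(C)(C)C)CC/C(C)=C\CO
F2 | step 23 | (Z)-C7 enal β-keto ester | CCOC(=O)C(C)C(=O)[C@H](OCOC)[C@H]1C(C)=CC[C@H](O[Si](C)(C)C(C)(C)C)[C@]1(C)[C@H](O[Si](C)(C)C(C)(C)C)CC/C(C)=C\C=O
F3 | step 23 | 8-hydroxy γ-lactone, 9-OMOM, 2,14-bis-TBS (mixture at C17) | C[Si](C)(C(C)(C)C)O[C@H]1CC=C(C)[C@@H]2[C@@H](OCOC)[C@@]3(O)[C@H](/C=C(/C)CC[C@@H](O[Si](C)(C)C(C)(C)C)[C@@]12C)OC(=O)C3C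
F4 | step 13 | ring A enone (C12 ketone) | CC1=C[C@@](C)([C@H](O[Si](C)(C)C(C)(C)C)CC/C(C)=C\COCc2ccc(OC)cc2)[C@@H](O[Si](C)(C)C(C)(C)C)CC1=O
F5 | step 13 | 12α-alcohol (C12 epimer of 21) | CC1=C[C@@](C)([C@H](O[Si](C)(C)C(C)(C)C)CC/C(C)=C\COCc2ccc(OC)cc2)[C@@H](O[Si](C)(C)C(C)(C)C)C[C@H]1O
F6 | step 13 | 12β-(4-nitrobenzoate) of 21 | CC1=C[C@@](C)([C@H](O[Si](C)(C)C(C)(C)C)CC/C(C)=C\COCc2ccc(OC)cc2)[C@@H](O[Si](C)(C)C(C)(C)C)C[C@@H]1OC(=O)c3ccc([N+](=O)[O-])cc3
F7 | step 15 | (9S)-hydroxy ester (C9 epimer of 25) | CCOC(=O)[C@@H](O)[C@H]1C(C)=CC[C@H](O[Si](C)(C)C(C)(C)C)[C@]1(C)[C@H](O[Si](C)(C)C(C)(C)C)CC/C(C)=C\COCc2ccc(OC)cc2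
F8 | step 15 | (9R)-9-(4-nitrobenzoate) of 25 | CCOC(=O)[C@H](OC(=O)c3ccc([N+](=O)[O-])cc3)[C@H]1C(C)=CC[C@H](O[Si](C)(C)C(C)(C)C)[C@]1(C)[C@H](O[Si](C)(C)C(C)(C)C)CC/C(C)=C\COCc2ccc(OC)cc2
F9 | step 17 | C8 aldehyde from 26 | O=C[C@H](OCOC)[C@H]1C(C)=CC[C@H](O[Si](C)(C)C(C)(C)C)[C@]1(C)[C@H](O[Si](C)(C)C(C)(C)C)CC/C(C)=C\COCc2ccc(OC)cc2
F10 | step 17 | β-hydroxy ester (C8 carbinol; mixture at C8 and C17) | CCOC(=O)C(C)C(O)[C@H](OCOC)[C@H]1C(C)=CC[C@H](O[Si](C)(C)C(C)(C)C)[C@]1(C)[C@H](O[Si](C)(C)C(C)(C)C)CC/C(C)=C\COCc2ccc(OC)cc2
F11 | step 22 | C19 allylic alcohol with C7 OPMB | OC/C(C)=C(OCOC)/[C@H](OCOC)[C@H]1C(C)=CC[C@H](O[Si](C)(C)C(C)(C)C)[C@]1(C)[C@H](O[Si](C)(C)C(C)(C)C)CC/C(C)=C\COCc2ccc(OC)cc2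
F12 | step 22 | C19 ethyl carbonate with C7 OPMB | CCOC(=O)OC/C(C)=C(OCOC)/[C@H](OCOC)[C@H]1C(C)=CC[C@H](O[Si](C)(C)C(C)(C)C)[C@]1(C)[C@H](O[Si](C)(C)C(C)(C)C)CC/C(C)=C\COCc2ccc(OC)cc2
F13 | step 22 | C19 ethyl carbonate with free C7 hydroxyl | CCOC(=O)OC/C(C)=C(OCOC)/[C@H](OCOC)[C@H]1C(C)=CC[C@H](O[Si](C)(C)C(C)(C)C)[C@]1(C)[C@H](O[Si](C)(C)C(C)(C)C)CC/C(C)=C\CO
F14 | step 26 | C7 dimethylsilyl ether of 36 | C[Si](C)(C(C)(C)C)O[C@H]1CC=C(C)[C@@H]2[C@@H](OCOC)[C@](OCOC)(C(C)=C)[C@H](/C=C(/C)CC[C@@H](O[Si](C)(C)C(C)(C)C)[C@@]12C)O[SiH](C)C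
F15 | step 26 | six-membered oxasilacycle (O7–SiMe2–C19–C17–C8–C7), (17R) | C[Si](C)(C(C)(C)C)O[C@H]1CC=C(C)[C@@H]2[C@@H](OCOC)[C@@]3(OCOC)[C@H](/C=C(/C)CC[C@@H](O[Si](C)(C)C(C)(C)C)[C@@]12C)O[Si](C)(C)C[C@@H]3C
F16 | step 26 | (17S)-C7,C19-diol (single epimer of 38) | C[Si](C)(C(C)(C)C)O[C@H]1CC=C(C)[C@@H]2[C@@H](OCOC)[C@](OCOC)([C@@H](C)CO)[C@H](/C=C(/C)CC[C@@H](O[Si](C)(C)C(C)(C)C)[C@@]12C)O
A1 | alternative 1 | C1–C9 (Z)-enone carrying ring A and a dioxolane-masked C8 ketone | CC(C)(C)[Si](C)(C)OCC1(OCCO1)C(=O)/C=C(/C)CC[C@@H](O[Si](C)(C)C(C)(C)C)[C@]2(C)C=C(C)CC[C@@H]2O[Si](C)(C)C(C)(C)C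
A2 | alternative 2 | 9-O-triethylsilyl ether of the target | CC(=O)O[C@H]1CC=C(C)[C@@H]2[C@@H](O[Si](CC)(CC)CC)[C@@]3(O)[C@H](/C=C(/C)CC[C@@H](OC(C)=O)[C@@]12C)OC(=O)[C@@H]3C
A3 | alternative 3 | briarane 2-alcohol with C14 TBS ether and C8/C9 acetonide | C[Si](C)(C(C)(C)C)O[C@H]1CC=C(C)[C@@H]2[C@H]4OC(C)(C)O[C@@]43[C@H](/C=C(/C)CC[C@@H](O)[C@@]12C)OC(=O)[C@@H]3C
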